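**Strategy.** Everything rests on opening pyran ring C at C3–C4. C3 carries the ester oxygen and C4 is the benzylic carbon on C4a of ring A, so this bond can be built as the C3=C4 double bond of a cyclic enol ester. One ring-closing metathesis closes ring C with the protected syringate already on C3 and leaves the preset C2 untouched. Its precursor is an acyclic aryl benzyl-type ether: O1–C2 is in place with defined configuration, C4a bears a vinyl group and C2 bears a 1-(aroyloxy)vinyl group. The C2 aryl group then sends hydrogen to the opposite face of C3=C4, which makes C3 cis, and hydrogenolysis frees six phenols.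

Key step: step 8

Atom labels (O1, C2, C3, C4, C4a, C8a; rings A, B, C) follow flavan numbering, also in the open-chain compounds.

Assumption: with (R)-BINOL/Ti(OiPr)4 the alkynylzinc is taken to attack the Re face of the aryl aldehyde, the same sense as in dialkylzinc additions with this catalyst. A Mosher ester check on the carbinol should confirm this before material is committed, and (S)-BINOL is the remedy if the sense is reversed.

**Step 1**
Reactants: 1 2,4,6-trihydroxybenzaldehyde
Product: 2 2,4-bis(benzyloxy)-6-hydroxybenzaldehyde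
Conditions: BnBr (2.05 equiv), K2CO3 (2.1 equiv), DMF, 0 °C → rt
Reagents that add atoms: benzyl bromide, BrCc1ccccc1
Why: Williamson etherification, in which the third hydroxyl is held in a hydrogen bond to the formyl oxygen and reacts much more slowly, so two equivalents of halide should stop at the dibenzyl ether.

**Step 2**
Reactants: 2 2,4-bis(benzyloxy)-6-hydroxybenzaldehyde
Product: 3 3,5-bis(benzyloxy)-2-vinylphenol
Conditions: Ph3PCH3Br (2.5 equiv), KOtBu (2.5 equiv), THF, 0 °C → rt
Reagents that add atoms: methyltriphenylphosphonium bromide, C[P+](c1ccccc1)(c1ccccc1)c1ccccc1.[Br-]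
Why: Wittig methylenation, in which the first equivalent of ylide only deprotonates the phenol and the excess converts the formyl group into the vinyl group, so no phenol protection is needed, and the electron-rich styrene 3 is taken on without storage.

**Step 3**
Reactants: 4 trimethylsilylacetylene; 5 3,4,5-tris(benzyloxy)benzaldehyde
Product: 7 (S)-1-[3,4,5-tris(benzyloxy)phenyl]-3-(trimethylsilyl)prop-2-yn-1-ol, via ethyl(trimethylsilylethynyl)zinc 6 (not isolated)
Conditions: 4 (3 equiv), Et2Zn (3 equiv), Cy2NH (5 mol %), Et2O, rt; (R)-BINOL (20 mol %), Ti(OiPr)4 (50 mol %); then 5, rt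
Reagents that add atoms: diethylzinc, CC[Zn]CC (its ethylzinc unit is held only in 6)
Why: Catalytic enantioselective alkynylzinc addition to an aromatic aldehyde under BINOL–titanium control, where Re-face delivery sets the carbinol centre in one step, which is shorter and more reliable than reducing the aryl alkynyl ketone, whose two unsaturated flanks a hydride-transfer catalyst can hardly tell apart.

**Step 4**
Reactants: 7 (S)-1-[3,4,5-tris(benzyloxy)phenyl]-3-(trimethylsilyl)prop-2-yn-1-ol
Product: 8 (R)-1-[3,4,5-tris(benzyloxy)phenyl]prop-2-yn-1-ol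
Conditions: K2CO3 (0.2 equiv), MeOH–THF, 0 °C → rt
Reagents that add atoms: none
Why: Methoxide-catalysed protodesilylation touches only the C–Si bond, and the descriptor changes from S to R merely because ethynyl ranks below aryl while silylethynyl ranks above it.

**Step 5**
Reactants: 9 syringic acid
Product: 10 4-(benzyloxy)-3,5-dimethoxybenzoic acid
Conditions: BnBr (1.5 equiv), NaOH (3.5 equiv), EtOH–H2O, reflux; then HCl
Reagents that add atoms: benzyl bromide, BrCc1ccccc1
Why: Williamson etherification of the phenoxide–carboxylate dianion, in which any benzyl ester formed alongside is saponified under the same conditions, so acidification should give the acid directly.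

**Step 6**
Reactants: 3 3,5-bis(benzyloxy)-2-vinylphenol; 8 (R)-1-[3,4,5-tris(benzyloxy)phenyl]prop-2-yn-1-ol
Product: 11 (S)-1,5-bis(benzyloxy)-2-vinyl-3-({1-[3,4,5-tris(benzyloxy)phenyl]prop-2-yn-1-yl}oxy)benzene
Conditions: PPh3 (1.5 equiv), DIAD (1.5 equiv), toluene, −20 → 0 °C
Reagents that add atoms: none
Why: Mitsunobu etherification, in which the phenoxide displaces the oxyphosphonium group by SN2 with inversion, turning (R)-8 into (S)-11 and so setting the future C2, while toluene, low temperature and the electron-withdrawing ethynyl group hold back ionisation of the benzylic centre.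

**Step 7**
Reactants: 11 (S)-1,5-bis(benzyloxy)-2-vinyl-3-({1-[3,4,5-tris(benzyloxy)phenyl]prop-2-yn-1-yl}oxy)benzene; 10 4-(benzyloxy)-3,5-dimethoxybenzoic acid
Product: 12 (R)-1-[3,5-bis(benzyloxy)-2-vinylphenoxy]-1-[3,4,5-tris(benzyloxy)phenyl]prop-2-en-2-yl 4-(benzyloxy)-3,5-dimethoxybenzoate
Conditions: [RuCl2(p-cymene)]2 (2 mol %), P(2-furyl)3 (4 mol %), Na2CO3 (8 mol %), toluene, 50 °C
Reagents that add atoms: none
Why: Ruthenium-catalysed Markovnikov hydroacyloxylation of a terminal alkyne, in which the weakly donating furylphosphine lets the carboxylate attack the internal carbon of the π-bound alkyne rather than a vinylidene terminus, the addition has no co-product, the near-neutral medium leaves the styrene and the C2–H alone (descriptor S to R by ranking only), and gold or platinum catalysts are avoided because they would trigger hydroarylation of ring A.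

**Step 8**
Reactants: 12 (R)-1-[3,5-bis(benzyloxy)-2-vinylphenoxy]-1-[3,4,5-tris(benzyloxy)phenyl]prop-2-en-2-yl 4-(benzyloxy)-3,5-dimethoxybenzoate
Product: 13 (2R)-5,7-bis(benzyloxy)-2-[3,4,5-tris(benzyloxy)phenyl]-2H-chromen-3-yl 4-(benzyloxy)-3,5-dimethoxybenzoate
Conditions: second-generation Hoveyda–Grubbs catalyst RuCl2(SIMes)(=CH-C6H4-2-OiPr) (SIMes = 1,3-dimesitylimidazolidin-2-ylidene; 2 × 5 mol %), 1,4-benzoquinone (20 mol %), toluene (2 mM), 60 °C, argon sparge, dark
Reagents that add atoms: none
Why: Ring-closing olefin metathesis by the carbene–metallacyclobutane cycle: the ruthenium alkylidene first exchanges with the monosubstituted styrene on C4a, the resulting aryl carbene adds across the 1-(aroyloxy)vinyl group in an intramolecular [2+2] step with ruthenium on the CH2 terminus, and cycloreversion releases 13 and Ru=CH2, which gives off ethylene when it loads the next styrene. The closest known reactions are the closure of o-vinylaryl allyl ethers to 2H-chromenes and the ring-closing metathesis of 1,1-disubstituted enol ethers, silyl enol ethers and enol esters made by Markovnikov acid addition to alkynes, all with carbene-ligated ruthenium catalysts. Ring C closes as a six-membered ring from a 1,7-diene, the new C3=C4 bond ending up endocyclic and conjugated with ring A. No stereocentre is created, and C2 is carried through because none of its four bonds takes part. The step needs site-selective loading and ring closure ahead of homocoupling: the gem-disubstituted enol ester can neither load the catalyst productively nor dimerise, the styrene is flanked by two ortho oxygen substituents that slow its dimerisation, the aryl ether holds both alkenes close, and high dilution with ethylene removal does the rest. It also needs C2 to stay intact: benzoquinone traps ruthenium hydrides that would move the double bond to C2=C3, and the 60 °C ceiling and exclusion of light keep 6π ring opening of the 2H-chromene and Claisen rearrangement of 12 out of play.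

**Step 9**
Reactants: 13 (2R)-5,7-bis(benzyloxy)-2-[3,4,5-tris(benzyloxy)phenyl]-2H-chromen-3-yl 4-(benzyloxy)-3,5-dimethoxybenzoate
Product: 14 (2R,3R)-5,7-bis(benzyloxy)-2-[3,4,5-tris(benzyloxy)phenyl]chroman-3-yl 4-(benzyloxy)-3,5-dimethoxybenzoate
Conditions: H2 (4 bar), 5% Rh/Al2O3, EtOAc–THF, rt, dark
Reagents that add atoms: none
Why: Heterogeneous syn hydrogenation of an enol ester, in which allylic strain with the C3 ester holds the C2 aryl group pseudoaxial over one face, so the alkene binds the metal by the other face, hydrogen enters C3 and C4 anti to the aryl group and C3 becomes R with the ester cis to the aryl group, and rhodium is chosen because it is far less prone than palladium to double-bond migration into C2=C3 and to cleavage of allylic, vinylic and benzylic C–O bonds.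

**Step 10**
Reactants: 14 (2R,3R)-5,7-bis(benzyloxy)-2-[3,4,5-tris(benzyloxy)phenyl]chroman-3-yl 4-(benzyloxy)-3,5-dimethoxybenzoate
Product: 15 (2R,3R)-epigallocatechin 3-O-(3,5-di-O-methylgallate) (target)
Conditions: H2 (1 bar), 20% Pd(OH)2/C, THF–MeOH, rt
Reagents that add atoms: none
Why: Catalytic hydrogenolysis of six aryl benzyl ethers, the standard last step for benzyl-protected flavan-3-ol esters, under which the ester, the methyl ethers and the cyclic C2–O1 bond are not cleaved and neither stereocentre is touched.

**Compound list**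

1 | 2,4,6-trihydroxybenzaldehyde | O=Cc1c(O)cc(O)cc1O | starting material
2 | 2,4-bis(benzyloxy)-6-hydroxybenzaldehyde | O=Cc1c(O)cc(OCc2ccccc2)cc1OCc1ccccc1 | intermediate
3 | 3,5-bis(benzyloxy)-2-vinylphenol | C=Cc1c(O)cc(OCc2ccccc2)cc1OCc1ccccc1 | intermediate
4 | trimethylsilylacetylene | C#C[Si](C)(C)C | starting material
5 | 3,4,5-tris(benzyloxy)benzaldehyde | O=Cc1cc(OCc2ccccc2)c(OCc2ccccc2)c(OCc2ccccc2)c1 | starting material
6 | ethyl(trimethylsilylethynyl)zinc (not isolated) | CC[Zn]C#C[Si](C)(C)C | intermediate
7 | (S)-1-[3,4,5-tris(benzyloxy)phenyl]-3-(trimethylsilyl)prop-2-yn-1-ol | O[C@H](C#C[Si](C)(C)C)c1cc(OCc2ccccc2)c(OCc2ccccc2)c(OCc2ccccc2)c1 | intermediate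
8 | (R)-1-[3,4,5-tris(benzyloxy)phenyl]prop-2-yn-1-ol | O[C@H](C#C)c1cc(OCc2ccccc2)c(OCc2ccccc2)c(OCc2ccccc2)c1 | intermediate
9 | syringic acid | COc1cc(C(=O)O)cc(OC)c1O | starting material
10 | 4-(benzyloxy)-3,5-dimethoxybenzoic acid | COc1cc(C(=O)O)cc(OC)c1OCc1ccccc1 | intermediate
11 | (S)-1,5-bis(benzyloxy)-2-vinyl-3-({1-[3,4,5-tris(benzyloxy)phenyl]prop-2-yn-1-yl}oxy)benzene | C=Cc1c(OCc2ccccc2)cc(OCc2ccccc2)cc1O[C@@H](C#C)c1cc(OCc2ccccc2)c(OCc2ccccc2)c(OCc2ccccc2)c1 | intermediate
12 | (R)-1-[3,5-bis(benzyloxy)-2-vinylphenoxy]-1-[3,4,5-tris(benzyloxy)phenyl]prop-2-en-2-yl 4-(benzyloxy)-3,5-dimethoxybenzoate | C=Cc1c(OCc2ccccc2)cc(OCc2ccccc2)cc1O[C@H](c1cc(OCc2ccccc2)c(OCc2ccccc2)c(OCc2ccccc2)c1)C(=C)OC(=O)c1cc(OC)c(OCc2ccccc2)c(OC)c1 | intermediate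
13 | (2R)-5,7-bis(benzyloxy)-2-[3,4,5-tris(benzyloxy)phenyl]-2H-chromen-3-yl 4-(benzyloxy)-3,5-dimethoxybenzoate | O=C(OC1=Cc2c(OCc3ccccc3)cc(OCc3ccccc3)cc2O[C@@H]1c1cc(OCc2ccccc2)c(OCc2ccccc2)c(OCc2ccccc2)c1)c1cc(OC)c(OCc2ccccc2)c(OC)c1 | intermediate
14 | (2R,3R)-5,7-bis(benzyloxy)-2-[3,4,5-tris(benzyloxy)phenyl]chroman-3-yl 4-(benzyloxy)-3,5-dimethoxybenzoate | COc1cc(C(=O)O[C@@H]2Cc3c(OCc4ccccc4)cc(OCc4ccccc4)cc3O[C@@H]2c2cc(OCc3ccccc3)c(OCc3ccccc3)c(OCc3ccccc3)c2)cc(OC)c1OCc1ccccc1 | intermediate
15 | (2R,3R)-epigallocatechin 3-O-(3,5-di-O-methylgallate) | COc1cc(C(=O)O[C@@H]2Cc3c(O)cc(O)cc3O[C@@H]2c2cc(O)c(O)c(O)c2)cc(OC)c1O | target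

**Step count.** Total steps: 10. Longest linear sequence: 7 steps (5 → 7 → 8 → 11 → 12 → 13 → 14 → 15; the branch from 1 is equally long).

**The three steps most likely to fail**

**Step 8 (ring-closing metathesis).**
- After loading at the styrene, the carbene may settle into a chelate with a neighbouring ether oxygen. It may then never engage the crowded gem-disubstituted enol ester alkene next to C2.
- In that case slow stilbene-type homocoupling, or catalyst decay to hydrides with alkene migration, would take over. If heat is used to force turnover, thermal ring opening of the product would erode C2.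
- The fallback sets out from 11 and comes back at 14. It brings in the C3 oxygen after ring closure instead of before.
- Semihydrogenation of the alkyne (H2, Pd/CaCO3 poisoned with Pb(OAc)2, quinoline, EtOAc) should give the (S)-allyl aryl ether F1.
- Ring-closing metathesis of its two monosubstituted alkenes uses the second-generation Grubbs catalyst RuCl2(=CHPh)(PCy3)(SIMes) in CH2Cl2 at 40 °C. It should give the (2S)-flav-3-ene F2, which has the same spatial arrangement at C2 with the descriptor changed by ranking only.
- Hydroboration–oxidation (BH3·THF; then NaOH, H2O2) places oxygen on C3 anti to the aryl group and should give the 2,3-trans flavan-3-ol F3.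
- Dess–Martin oxidation should give the flavan-3-one F4.
- LiBH(s-Bu)3 in THF at −78 °C attacks anti to the C2 aryl group and should give the 2,3-cis flavan-3-ol F5.
- Carbodiimide esterification with 10 (EDC·HCl, DMAP, CH2Cl2) leads to 14.

**Step 7 (hydroacyloxylation).**
- Regiochemical leakage is possible through carboxylate attack at the terminal carbon by way of a vinylidene.
- Addition at the internal carbon may be sluggish, since it sits next to the branched and inductively withdrawing C2. The metal may also engage the styrene.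
- The fallback sets out from 11 and comes back at 12. It fixes the regiochemistry with boron first.
- Copper-catalysed α-selective protoboration, which favours the internal boronate for propargylic ethers ((SIMes)CuCl, NaOtBu, B2pin2, MeOH, THF, −50 to −15 °C), should give the (S)-internal vinylboronic pinacol ester F6.
- KHF2 in MeOH–H2O should convert it into the potassium alkenyltrifluoroborate F7.
- A Chan–Lam-type oxidative C–O coupling with acid 10 (CuBr, DMAP, 4 Å molecular sieves, O2, MeCN, 60 °C) should deliver 12.

**Step 9 (hydrogenation).**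
- Hydrogen uptake at the hindered trisubstituted alkene may be slow.
- The double bond may migrate into C2=C3, with loss of the C2 information.
- The allylic C2–O1 or the vinylic C3–O bond may be hydrogenolysed, or facial selectivity may be incomplete.
- The fallback sets out from 13 and comes back at 14. It replaces face-selective hydrogen addition to the alkene by face-selective hydride addition to a ketone.
- MeLi (2 equiv, THF, −78 °C) cleaves the enol ester to the regiodefined lithium flav-3-en-3-olate F8. Protonation at C4 with AcOH at −78 °C, before it can equilibrate towards C2, should give the flavan-3-one F4.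
- LiBH(s-Bu)3 at −78 °C should then give the 2,3-cis flavan-3-ol F5, and esterification with 10 (EDC·HCl, DMAP, CH2Cl2) leads to 14.

**Further compounds**

F1 | step 8 | (S)-1,5-bis(benzyloxy)-2-vinyl-3-({1-[3,4,5-tris(benzyloxy)phenyl]prop-2-en-1-yl}oxy)benzene | C=Cc1c(OCc2ccccc2)cc(OCc2ccccc2)cc1O[C@@H](C=C)c1cc(OCc2ccccc2)c(OCc2ccccc2)c(OCc2ccccc2)c1
F2 | step 8 | (2S)-5,7-bis(benzyloxy)-2-[3,4,5-tris(benzyloxy)phenyl]-2H-chromene | C1=Cc2c(OCc3ccccc3)cc(OCc3ccccc3)cc2O[C@@H]1c1cc(OCc2ccccc2)c(OCc2ccccc2)c(OCc2ccccc2)c1
F3 | step 8 | (2R,3S)-5,7-bis(benzyloxy)-2-[3,4,5-tris(benzyloxy)phenyl]chroman-3-ol | O[C@H]1Cc2c(OCc3ccccc3)cc(OCc3ccccc3)cc2O[C@@H]1c1cc(OCc2ccccc2)c(OCc2ccccc2)c(OCc2ccccc2)c1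
F4 | step 8 | (2R)-5,7-bis(benzyloxy)-2-[3,4,5-tris(benzyloxy)phenyl]chroman-3-one | O=C1Cc2c(OCc3ccccc3)cc(OCc3ccccc3)cc2O[C@@H]1c1cc(OCc2ccccc2)c(OCc2ccccc2)c(OCc2ccccc2)c1
F5 | step 8 | (2R,3R)-5,7-bis(benzyloxy)-2-[3,4,5-tris(benzyloxy)phenyl]chroman-3-ol | O[C@@H]1Cc2c(OCc3ccccc3)cc(OCc3ccccc3)cc2O[C@@H]1c1cc(OCc2ccccc2)c(OCc2ccccc2)c(OCc2ccccc2)c1
F6 | step 7 | (S)-2-{3-[3,5-bis(benzyloxy)-2-vinylphenoxy]-3-[3,4,5-tris(benzyloxy)phenyl]prop-1-en-2-yl}-4,4,5,5-tetramethyl-1,3,2-dioxaborolane | C=Cc1c(OCc2ccccc2)cc(OCc2ccccc2)cc1O[C@H](c1cc(OCc2ccccc2)c(OCc2ccccc2)c(OCc2ccccc2)c1)C(=C)B1OC(C)(C)C(C)(C)O1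
F7 | step 7 | potassium (S)-{3-[3,5-bis(benzyloxy)-2-vinylphenoxy]-3-[3,4,5-tris(benzyloxy)phenyl]prop-1-en-2-yl}trifluoroborate | C=Cc1c(OCc2ccccc2)cc(OCc2ccccc2)cc1O[C@H](c1cc(OCc2ccccc2)c(OCc2ccccc2)c(OCc2ccccc2)c1)C(=C)[B-](F)(F)F.[K+]
F8 | step 9 | lithium (2R)-5,7-bis(benzyloxy)-2-[3,4,5-tris(benzyloxy)phenyl]-2H-chromen-3-olate | [Li+].[O-]C1=Cc2c(OCc3ccccc3)cc(OCc3ccccc3)cc2O[C@@H]1c1cc(OCc2ccccc2)c(OCc2ccccc2)c(OCc2ccccc2)c1
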